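**Retrosynthetic overview** (ring carbons of the cyclohexene: C1 aroyl-bearing, C2 prenyl-bearing, C3 methyl-bearing, C4 alkene CH, C5 CH2, C6 phenyl-bearing)

1. The target is traced back, through ortho-O-demethylation, loss of a temporary CO2Me group at C1, a Wittig reaction and a Claisen rearrangement, to a bridged lactone in which an O–C(=O) unit spans C4 and C1.
2. This 2-oxabicyclo[2.2.2]octenone is cut at C4–C5 and C1–C6 into styrene and a 3-aroyl-5-methyl-2H-pyran-2-one, joined by one catalytic asymmetric inverse-electron-demand Diels–Alder reaction.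
3. Enabling feature: C1 carries the aroyl C=O and stands 1,4 to the alkene carbon C4, with C2–C3 between them. Tied by a CO2 bridge, C1–C2–C3–C4 becomes the diene of a 2-pyranone ring (O1, C2(=O), C3 to C6), electron-poor and chelating through its lactone and ketone carbonyls.
4. The bridge is then used twice before it leaves: its C4–O bond hands the side chain to C2 on its own face (this sets C2 against C6 and moves the alkene to C3=C4), and its carbonyl carbon departs as CO2, after which C1 settles by equilibration.
5. Ring order: pyranone (step 2), carbocycle inside the bicyclic lactone (step 3), lactone ring opened (step 4); the arene is bought.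

Key step: step 3

Remark on the chemistry: the ligand has to leave open the diene face that leads to 7; the enantiomer that does so is fixed in a first screen.

Step 1
Reactants: 1 1-(2,4,6-trimethoxyphenyl)ethan-1-one
Product: 2 methyl 3-oxo-3-(2,4,6-trimethoxyphenyl)propanoate
Conditions: NaH (2.5 equiv), dimethyl carbonate, THF, reflux; then aq. HCl
Reagents that add atoms: dimethyl carbonate, COC(=O)OC
Why: Crossed Claisen condensation of the only enolisable position of the ketone with a carbonate that cannot enolise, driven by deprotonation of the β-keto ester formed.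

Step 2
Reactants: 2 methyl 3-oxo-3-(2,4,6-trimethoxyphenyl)propanoate; 3 (2E)-3-ethoxy-2-methylprop-2-enal
Product: 5 5-methyl-3-(2,4,6-trimethoxybenzoyl)-2H-pyran-2-one, via Knoevenagel dienoate 4 (not isolated)
Conditions: piperidine (cat.), AcOH (cat.), toluene, 80 °C; then p-TsOH·H2O (cat.), toluene, 110 °C
Reagents that add atoms: none
Why: Knoevenagel condensation at the aldehyde, then acid-promoted hydrolysis of the vinylogous ester terminus and enol-lactonisation onto the methyl ester, made irreversible by loss of methanol; this is the vinylogous counterpart of the 3-acylcoumarin synthesis from salicylaldehyde and a β-keto ester and of the preparation of 3-carbomethoxy-2-pyranone from a malonate.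

Step 3
Reactants: 5 5-methyl-3-(2,4,6-trimethoxybenzoyl)-2H-pyran-2-one; 6 styrene
Product: 7 (1R,4R,8S)-6-methyl-8-phenyl-4-(2,4,6-trimethoxybenzoyl)-2-oxabicyclo[2.2.2]oct-5-en-3-one
Conditions: Cu(OTf)2 (10 mol %), chiral 2,2'-(propane-2,2-diyl)bis(4-tert-butyl-4,5-dihydro-1,3-oxazole) (11 mol %, enantiomer chosen for the configuration of 7), styrene (3 equiv), 4 Å molecular sieves, CH2Cl2, −20 °C to rt
Reagents that add atoms: none
Why: The bis(oxazoline)–Cu(OTf)2 complex should bind the lactone and ketone carbonyls of 5 in a six-membered chelate, which lowers the LUMO of the pyranone diene and fixes its geometry, so that styrene adds in an asynchronous concerted inverse-electron-demand Diels–Alder reaction, its CH2 terminus bonding to C6 of the pyranone and its benzylic carbon to C3. The closest known reaction types are the copper–bis(oxazoline) catalysed inverse-demand cycloaddition of 3-carboalkoxy-2-pyranones with enol ethers and with indene-type styrenes, and the uncatalysed addition of styrenes to electron-poor 2-pyranones. The six-membered carbocycle is closed by the suprafacial [4+2] event itself, both bonds forming in the one step and turning the pyranone into the 2-oxabicyclo[2.2.2]octenone, which should not lose CO2 at or below room temperature. The phenyl-bearing carbon is set by the endo approach (phenyl under the diene, hence anti to the O–C(=O) bridge), and its absolute configuration and that of the two bridgeheads by the tert-butyl groups of the ligand, which leave one face of the chelated diene open. The step needs regioselectivity, secured by the polarisation of both partners (the aroyl and lactone carbonyls make C6 the acceptor end, phenyl makes the CH2 the donor end), and endo and facial selectivity, secured by secondary overlap and the rigid chelate.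

Step 4
Reactants: 7 (1R,4R,8S)-6-methyl-8-phenyl-4-(2,4,6-trimethoxybenzoyl)-2-oxabicyclo[2.2.2]oct-5-en-3-one
Product: 8 methyl (1R,4R,6S)-4-hydroxy-3-methyl-6-phenyl-1-(2,4,6-trimethoxybenzoyl)cyclohex-2-ene-1-carboxylate
Conditions: K2CO3 (0.2 equiv), MeOH, 0 °C to rt; aq. NH4Cl
Reagents that add atoms: methanol, CO
Why: Methanolysis (transesterification) of a strained bridged lactone by acyl–oxygen cleavage, so the carbinol configuration at C4 is untouched, while the ketone is shielded by the 2,6-dimethoxyaryl group and the quaternary C1, which also cannot enolise.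

Step 5
Reactants: 8 methyl (1R,4R,6S)-4-hydroxy-3-methyl-6-phenyl-1-(2,4,6-trimethoxybenzoyl)cyclohex-2-ene-1-carboxylate
Product: 10 methyl (1R,2R,6S)-3-methyl-2-(2-oxoethyl)-6-phenyl-1-(2,4,6-trimethoxybenzoyl)cyclohex-3-ene-1-carboxylate, via allyl vinyl ether 9 (not isolated)
Conditions: Pd(OCOCF3)2 (5 mol %), 4,7-diphenyl-1,10-phenanthroline (5 mol %), butyl vinyl ether, Et3N, 75 °C; then xylene, 180 °C (sealed tube)
Reagents that add atoms: butyl vinyl ether, C=COCCCC
Why: Palladium-catalysed transfer vinylation of the allylic alcohol followed by Claisen rearrangement ([3,3], suprafacial across the allyl unit), so the new C–C bond at C2 forms on the face that carried the C4–O bond, which puts the side chain cis to the ester at C1 and trans to phenyl at C6 and moves the alkene to C3=C4.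

Step 6
Reactants: 10 methyl (1R,2R,6S)-3-methyl-2-(2-oxoethyl)-6-phenyl-1-(2,4,6-trimethoxybenzoyl)cyclohex-3-ene-1-carboxylate
Product: 11 methyl (1R,2R,6S)-3-methyl-2-(3-methylbut-2-en-1-yl)-6-phenyl-1-(2,4,6-trimethoxybenzoyl)cyclohex-3-ene-1-carboxylate
Conditions: i-PrPPh3I, n-BuLi, THF, 0 °C; then 10, −78 °C to 0 °C
Reagents that add atoms: isopropyltriphenylphosphonium iodide, CC(C)[P+](c1ccccc1)(c1ccccc1)c1ccccc1.[I-]
Why: Wittig reaction of a non-stabilised ylide with the aldehyde, which should leave alone the ester and the ketone (flanked by a quaternary carbon and a 2,6-disubstituted arene) and touches no stereocentre.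

Step 7
Reactants: 11 methyl (1R,2R,6S)-3-methyl-2-(3-methylbut-2-en-1-yl)-6-phenyl-1-(2,4,6-trimethoxybenzoyl)cyclohex-3-ene-1-carboxylate
Product: 12 [(1R,2S,6R)-3-methyl-2-(3-methylbut-2-en-1-yl)-6-phenylcyclohex-3-en-1-yl](2,4,6-trimethoxyphenyl)methanone
Conditions: LiCl (3 equiv), H2O (2 equiv), DMSO, 150 °C
Reagents that add atoms: none
Why: Krapcho dealkoxycarbonylation (chloride attacks the ester methyl, the β-keto carboxylate loses CO2), with protonation of the enolate under equilibrating conditions, so C1 should settle with the aroyl group on the face the ester occupied: aroyl and phenyl trans and both equatorial, aroyl cis to the pseudoaxial prenyl group, which avoids allylic strain with the C3 methyl.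

Step 8
Reactants: 12 [(1R,2S,6R)-3-methyl-2-(3-methylbut-2-en-1-yl)-6-phenylcyclohex-3-en-1-yl](2,4,6-trimethoxyphenyl)methanone
Product: 13 (2-hydroxy-4,6-dimethoxyphenyl)[(1R,2S,6R)-3-methyl-2-(3-methylbut-2-en-1-yl)-6-phenylcyclohex-3-en-1-yl]methanone
Conditions: BCl3 (1.5 equiv), CH2Cl2, −78 °C to 0 °C; then H2O
Reagents that add atoms: none
Why: Chelation-controlled mono-O-demethylation of an aryl methyl ether ortho to a ketone, in which the two ortho methoxy groups are equivalent, the para one is not activated, and the boron chelate formed should stop a second cleavage.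

**Compound list**

1 | 1-(2,4,6-trimethoxyphenyl)ethan-1-one | CC(=O)c1c(OC)cc(OC)cc1OC | starting material
2 | methyl 3-oxo-3-(2,4,6-trimethoxyphenyl)propanoate | COC(=O)CC(=O)c1c(OC)cc(OC)cc1OC | intermediate
3 | (2E)-3-ethoxy-2-methylprop-2-enal | CCO/C=C(\C)C=O | starting material
4 | methyl (4E)-5-ethoxy-4-methyl-2-(2,4,6-trimethoxybenzoyl)penta-2,4-dienoate (both geometries at the 2,3-double bond) | CCO/C=C(\C)C=C(C(=O)OC)C(=O)c1c(OC)cc(OC)cc1OC | intermediate
5 | 5-methyl-3-(2,4,6-trimethoxybenzoyl)-2H-pyran-2-one | COc1cc(OC)c(C(=O)c2cc(C)coc2=O)c(OC)c1 | intermediate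
6 | styrene | C=Cc1ccccc1 | starting material
7 | (1R,4R,8S)-6-methyl-8-phenyl-4-(2,4,6-trimethoxybenzoyl)-2-oxabicyclo[2.2.2]oct-5-en-3-one (phenyl anti to the lactone bridge) | O=C1O[C@@H]2C[C@@H](c3ccccc3)[C@@]1(C(=O)c1c(OC)cc(OC)cc1OC)C=C2C | intermediate
8 | methyl (1R,4R,6S)-4-hydroxy-3-methyl-6-phenyl-1-(2,4,6-trimethoxybenzoyl)cyclohex-2-ene-1-carboxylate | COC(=O)[C@]1(C(=O)c2c(OC)cc(OC)cc2OC)C=C(C)[C@H](O)C[C@H]1c1ccccc1 | intermediate
9 | methyl (1R,4R,6S)-4-(ethenyloxy)-3-methyl-6-phenyl-1-(2,4,6-trimethoxybenzoyl)cyclohex-2-ene-1-carboxylate | COC(=O)[C@]1(C(=O)c2c(OC)cc(OC)cc2OC)C=C(C)[C@H](OC=C)C[C@H]1c1ccccc1 | intermediate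
10 | methyl (1R,2R,6S)-3-methyl-2-(2-oxoethyl)-6-phenyl-1-(2,4,6-trimethoxybenzoyl)cyclohex-3-ene-1-carboxylate | COC(=O)[C@]1(C(=O)c2c(OC)cc(OC)cc2OC)[C@H](CC=O)C(C)=CC[C@H]1c1ccccc1 | intermediate
11 | methyl (1R,2R,6S)-3-methyl-2-(3-methylbut-2-en-1-yl)-6-phenyl-1-(2,4,6-trimethoxybenzoyl)cyclohex-3-ene-1-carboxylate | COC(=O)[C@]1(C(=O)c2c(OC)cc(OC)cc2OC)[C@H](CC=C(C)C)C(C)=CC[C@H]1c1ccccc1 | intermediate
12 | [(1R,2S,6R)-3-methyl-2-(3-methylbut-2-en-1-yl)-6-phenylcyclohex-3-en-1-yl](2,4,6-trimethoxyphenyl)methanone | COc1cc(OC)c(C(=O)[C@@H]2[C@H](CC=C(C)C)C(C)=CC[C@H]2c2ccccc2)c(OC)c1 | intermediate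
13 | (2-hydroxy-4,6-dimethoxyphenyl)[(1R,2S,6R)-3-methyl-2-(3-methylbut-2-en-1-yl)-6-phenylcyclohex-3-en-1-yl]methanone | COc1cc(O)c(C(=O)[C@@H]2[C@H](CC=C(C)C)C(C)=CC[C@H]2c2ccccc2)c(OC)c1 | target

Total step count: 8. Longest linear sequence: 8 steps (1 to 13).

**Steps most likely to fail**

Step 3. The cycloaddition may be slow, or its endo and facial discrimination may erode, because the twisted 2,4,6-trimethoxyphenyl ring crowds the chelated diene and styrene is a weaker donor than the alkenes usually used. The fallback sets out from 5 and 6 and returns at 8. Uncatalysed cycloaddition (toluene, 90 °C) should give the endo lactone as a racemate, that is 7 together with its enantiomer, the (1S,4S,8R)-lactone F1. Methanolysis as in step 4 gives 8 together with its enantiomer, the (1S,4S,6R)-hydroxy ester F2. Kinetic resolution by lipase-catalysed acylation (immobilised Candida antarctica lipase B, vinyl butanoate, tert-butyl methyl ether, 40 °C) follows; by the empirical rule for secondary carbinols the (4R)-alcohol 8 is the one acylated, to its butanoate F3, which is separated from unreacted F2 by chromatography. K2CO3 in MeOH then cleaves F3 back to 8, where the route is rejoined.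

Step 5. Vinyl transfer to the hindered secondary allylic alcohol may stay incomplete, the hydroxy ester may close back to lactone 7 on heating, or elimination may compete with the rearrangement at 180 °C. The fallback sets out from 8 and returns at 10. Acetylation (Ac2O, DMAP, pyridine) gives the acetate F4, whose acetyl methyl is the only acidic position because C1 is quaternary. Ireland–Claisen rearrangement (LiN(SiMe3)2, Me3SiCl, Et3N, THF, −78 °C to 60 °C; aqueous work-up) transfers the two-carbon unit to C2 on the same face and gives the carboxylic acid F5, that is 10 with CH2CO2H in place of CH2CHO. Thioesterification (EtSH, N-ethyl-N'-(3-dimethylaminopropyl)carbodiimide hydrochloride, DMAP) gives the S-ethyl thioester F6, and Fukuyama reduction (Et3SiH, Pd/C, acetone, rt) gives aldehyde 10.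

Step 2. Ring closure may run through the ketone oxygen (pyran or pyrylium formation) instead of the ester, or the hindered β-keto ester may condense sluggishly. The fallback sets out from 3 and returns at 5, replacing steps 1 and 2; Meldrum's acid and 1,3,5-trimethoxybenzene are bought. Knoevenagel condensation of 3 with Meldrum's acid (piperidine, AcOH, CH2Cl2) gives the alkylidene derivative F7. Warm aqueous acid hydrolyses the enol ether and opens the dioxanedione onto the enol oxygen to give 5-methyl-2-oxo-2H-pyran-3-carboxylic acid F8, the vinylogue of the coumarin-3-carboxylic acid synthesis. Oxalyl chloride with catalytic DMF gives the acid chloride F9, and Friedel–Crafts acylation of 1,3,5-trimethoxybenzene (SnCl4, CH2Cl2, −20 °C), whose three free positions are equivalent, gives 5.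

**Further compounds**

F1 | step 3 | (1S,4S,8R)-6-methyl-8-phenyl-4-(2,4,6-trimethoxybenzoyl)-2-oxabicyclo[2.2.2]oct-5-en-3-one (enantiomer of 7) | O=C1O[C@H]2C[C@H](c3ccccc3)[C@]1(C(=O)c1c(OC)cc(OC)cc1OC)C=C2C
F2 | step 3 | methyl (1S,4S,6R)-4-hydroxy-3-methyl-6-phenyl-1-(2,4,6-trimethoxybenzoyl)cyclohex-2-ene-1-carboxylate (enantiomer of 8) | COC(=O)[C@@]1(C(=O)c2c(OC)cc(OC)cc2OC)C=C(C)[C@@H](O)C[C@@H]1c1ccccc1
F3 | step 3 | methyl (1R,4R,6S)-4-(butanoyloxy)-3-methyl-6-phenyl-1-(2,4,6-trimethoxybenzoyl)cyclohex-2-ene-1-carboxylate | COC(=O)[C@]1(C(=O)c2c(OC)cc(OC)cc2OC)C=C(C)[C@H](OC(=O)CCC)C[C@H]1c1ccccc1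
F4 | step 5 | methyl (1R,4R,6S)-4-(acetyloxy)-3-methyl-6-phenyl-1-(2,4,6-trimethoxybenzoyl)cyclohex-2-ene-1-carboxylate | COC(=O)[C@]1(C(=O)c2c(OC)cc(OC)cc2OC)C=C(C)[C@H](OC(C)=O)C[C@H]1c1ccccc1
F5 | step 5 | 2-[(1R,5S,6R)-6-(methoxycarbonyl)-2-methyl-5-phenyl-6-(2,4,6-trimethoxybenzoyl)cyclohex-2-en-1-yl]acetic acid | COC(=O)[C@]1(C(=O)c2c(OC)cc(OC)cc2OC)[C@H](CC(=O)O)C(C)=CC[C@H]1c1ccccc1
F6 | step 5 | methyl (1R,2R,6S)-2-[2-(ethylsulfanyl)-2-oxoethyl]-3-methyl-6-phenyl-1-(2,4,6-trimethoxybenzoyl)cyclohex-3-ene-1-carboxylate | COC(=O)[C@]1(C(=O)c2c(OC)cc(OC)cc2OC)[C@H](CC(=O)SCC)C(C)=CC[C@H]1c1ccccc1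
F7 | step 2 | 5-[(2E)-3-ethoxy-2-methylprop-2-en-1-ylidene]-2,2-dimethyl-1,3-dioxane-4,6-dione | CCO/C=C(\C)C=C1C(=O)OC(C)(C)OC1=O
F8 | step 2 | 5-methyl-2-oxo-2H-pyran-3-carboxylic acid | Cc1coc(=O)c(C(=O)O)c1
F9 | step 2 | 5-methyl-2-oxo-2H-pyran-3-carbonyl chloride | Cc1coc(=O)c(C(=O)Cl)c1
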